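Numbering used throughout: C1 lactone C=O, C2 (Me), C3 ketone, C4 (OH, CH2OH), C5, C6(Me)=C7, C8 (Me), C9, C10 (=CH2), C11=C12(Me), C13 (Et)–O.
Retrosynthesis, in order: C10=CH2 is traced back to C10=O, which makes C8 the only open β-carbon of a cross-conjugated dienone C8=C9–C10(=O)–C11=C12 (C12 is β,β-disubstituted). C7–C8 is then cut to a C7 alkenylboron, then the B–C7=C6 unit to a C3–O-tethered vinylboronate plus a C6 methallyl group, then C10–C11, the C13–O ester and C2–C3.
The enabling feature is that O3 sits 1,5 to C7, so a seven-membered O3–B–C7=C6–C5–C4–C3 ring can hold the boron and can only contain the Z alkene.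
Forward: a C1–C6 acid (acetonide ring on C4–O/C4–CH2O) is esterified with a C11–C13 Z-iodoalkenol, C8–C10 is added as crotonaldehyde and oxidised, the oxaborepine ring is built on C3–OH, and the 14-membered ring is closed last at C7–C8.
Helpers leave in order: boron (in the ring closure), C10=O (methylenation), C3–OH (oxidation), acetonide (hydrolysis).
Stereochemistry: C4 from Sharpless epoxidation; C2 from an Evans syn-aldol, protected by keeping C3 as a carbinol; C13 from (S)-pent-1-yn-3-ol; Z-C11=C12 from chelate-controlled anti-carbomagnesiation; Z-C6=C7 from the boron ring; C8 from (R)-BINAP on rhodium.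

Key step: step 16

Assumption: (S)-pent-1-yn-3-ol is taken as a purchasable enantiopure alcohol, and the 2R centre between the two carbonyl groups is taken to hold its configuration under the buffered, base-free conditions of the last two steps.

Step 1
Reactants: 1 prop-2-yn-1-ol; 2 (2-methylprop-2-en-1-yl)magnesium chloride
Product: 4 dienol 4-methyl-2-methylidenepent-4-en-1-ol, via alkenylmagnesium alkoxide 3 (not isolated)
Conditions: 2 (2.5 equiv), CuI (5 mol %), THF, 0 °C → reflux; aq. NH4Cl
Reagents that add atoms: none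
Why: hydroxyl-directed anti-carbomagnesiation of a propargylic alcohol: the first equivalent of Grignard reagent forms the alkoxide, the second adds the methallyl group to the inner alkyne carbon because magnesium ends in a five-membered alkoxide chelate, and protonation should give the 1,1-disubstituted allylic alcohol (no stereocentre).

Step 2
Reactants: 4 4-methyl-2-methylidenepent-4-en-1-ol
Product: 5 (S)-[2-(2-methylprop-2-en-1-yl)oxiran-2-yl]methanol
Conditions: Ti(OiPr)4 (10 mol %), L-(+)-diethyl tartrate (12 mol %), t-BuOOH (2 equiv, in decane), 4 Å MS, CH2Cl2, −20 °C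
Reagents that add atoms: tert-butyl hydroperoxide, CC(C)(C)OO
Why: Sharpless asymmetric epoxidation: only the allylic-alcohol alkene is epoxidised because oxygen is delivered inside the titanium–tartrate–alkoxide complex, and L-(+)-tartrate should give the S epoxide in the sense established for 2-substituted allylic alcohols, which sets the future C4.

Step 3
Reactants: 5 (S)-[2-(2-methylprop-2-en-1-yl)oxiran-2-yl]methanol
Product: 6 (S)-2-{[(4-methoxybenzyl)oxy]methyl}-4-methylpent-4-ene-1,2-diol
Conditions: 4-MeOC6H4CH2OH (3 equiv), NaH (2.2 equiv), DMF, 0 → 60 °C; H2O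
Reagents that add atoms: 4-methoxybenzyl alcohol, COc1ccc(CO)cc1
Why: base-mediated SN2 alcoholysis of the 2,2-disubstituted epoxide at its CH2 terminus leaves the C4–O bond intact (retention), and the competing Payne rearrangement is degenerate here (it returns the same enantiomer of 5), so the two CH2O arms become differentiated without loss of configuration.

Step 4
Reactants: 6 (S)-2-{[(4-methoxybenzyl)oxy]methyl}-4-methylpent-4-ene-1,2-diol
Product: 7 (R)-4-{[(4-methoxybenzyl)oxy]methyl}-2,2-dimethyl-4-(2-methylprop-2-en-1-yl)-1,3-dioxolane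
Conditions: Me2C(OMe)2, PPTS (cat.), CH2Cl2, rt
Reagents that add atoms: 2,2-dimethoxypropane, COC(C)(C)OC
Why: acid-catalysed transketalisation ties the tertiary C4–OH and the free primary OH (the only 1,2-diol present) into a dioxolane; the stereocentre is untouched and only its CIP descriptor changes.

Step 5
Reactants: 7 (R)-4-{[(4-methoxybenzyl)oxy]methyl}-2,2-dimethyl-4-(2-methylprop-2-en-1-yl)-1,3-dioxolane
Product: 8 (R)-[2,2-dimethyl-4-(2-methylprop-2-en-1-yl)-1,3-dioxolan-4-yl]methanol
Conditions: DDQ (1.3 equiv), CH2Cl2/pH 7 buffer (10:1), 0 °C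
Reagents that add atoms: none
Why: oxidative cleavage of the 4-methoxybenzyl ether (benzylic hydride abstraction, hydrolysis of the oxocarbenium ion) frees the arm that becomes C3, the isolated 1,1-disubstituted alkene and the acetonide being inert to buffered DDQ.

Step 6
Reactants: 8 (R)-[2,2-dimethyl-4-(2-methylprop-2-en-1-yl)-1,3-dioxolan-4-yl]methanol
Product: 9 (S)-2,2-dimethyl-4-(2-methylprop-2-en-1-yl)-1,3-dioxolane-4-carbaldehyde
Conditions: DMP, pyridine, CH2Cl2, 0 °C → rt
Reagents that add atoms: none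
Why: Dess–Martin oxidation of a neopentyl primary alcohol; the aldehyde has no α-hydrogen and cannot epimerise.

Step 7
Reactants: 9 (S)-2,2-dimethyl-4-(2-methylprop-2-en-1-yl)-1,3-dioxolane-4-carbaldehyde; 10 (R)-4-benzyl-3-propanoyl-1,3-oxazolidin-2-one
Product: 12 (R)-4-benzyl-3-{(2R,3R)-3-[(S)-2,2-dimethyl-4-(2-methylprop-2-en-1-yl)-1,3-dioxolan-4-yl]-3-hydroxy-2-methylpropanoyl}-1,3-oxazolidin-2-one, via dibutylboron (Z)-enolate 11 (not isolated)
Conditions: 10, Bu2BOTf, iPr2NEt, CH2Cl2, −78 → 0 °C; then 9, −78 → 0 °C; pH 7 buffer, MeOH, H2O2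
Reagents that add atoms: none
Why: Evans syn-aldol reaction: the (Z)-boron enolate reacts through a Zimmerman–Traxler chair in which the (R)-benzyl auxiliary dictates the enolate face, setting C2 as R (the C3 carbinol, expected R, is erased later by oxidation).

Step 8
Reactants: 12 the aldol adduct
Product: 13 (R)-4-benzyl-3-{(2R,3R)-3-[(S)-2,2-dimethyl-4-(2-methylprop-2-en-1-yl)-1,3-dioxolan-4-yl]-2-methyl-3-[(triethylsilyl)oxy]propanoyl}-1,3-oxazolidin-2-one
Conditions: TESOTf, 2,6-lutidine, CH2Cl2, −78 → 0 °C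
Reagents that add atoms: triethylsilyl trifluoromethanesulfonate, CC[Si](CC)(CC)OS(=O)(=O)C(F)(F)F
Why: silyl triflate silylation of the hindered C3 carbinol prevents β-lactone formation and self-acylation in the later esterification; no stereocentre is touched.

Step 9
Reactants: 13 the C3 triethylsilyl ether of the aldol adduct
Product: 15 (2R,3R)-3-[(S)-2,2-dimethyl-4-(2-methylprop-2-en-1-yl)-1,3-dioxolan-4-yl]-2-methyl-3-[(triethylsilyl)oxy]propanoic acid, via peroxy acid 14 (not isolated)
Conditions: LiOH, H2O2, THF/H2O (3:1), 0 °C; Na2SO3; 1 M HCl to pH 3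
Reagents that add atoms: hydrogen peroxide, OO
Why: lithium hydroperoxide attacks the exocyclic imide carbonyl selectively and the peroxy acid is reduced by sulfite, which should release the acid without epimerising C2 and return the auxiliary.

Step 10
Reactants: 16 (S)-pent-1-yn-3-ol
Product: 18 (S,Z)-1-iodo-2-methylpent-1-en-3-ol, via alkenylmagnesium alkoxide 17 (not isolated)
Conditions: MeMgBr (3 equiv), CuI (10 mol %), THF, −10 °C → rt; then I2, −78 → 0 °C
Reagents that add atoms: methylmagnesium bromide, C[Mg]Br; iodine, II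
Why: copper-catalysed anti-carbomagnesiation of the propargylic alkoxide places the methyl group on the future C12 and magnesium on the future C11 cis to the carbinol carbon (five-membered chelate), and iodinolysis with retention should give the Z iodide; the carbinol centre (future C13) is not involved.

Step 11
Reactants: 15 the silyloxy acid; 18 (S,Z)-1-iodo-2-methylpent-1-en-3-ol
Product: 20 (S,Z)-1-iodo-2-methylpent-1-en-3-yl (2R,3R)-3-[(S)-2,2-dimethyl-4-(2-methylprop-2-en-1-yl)-1,3-dioxolan-4-yl]-2-methyl-3-[(triethylsilyl)oxy]propanoate, via mixed trichlorobenzoic anhydride 19 (not isolated)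
Conditions: 2,4,6-Cl3C6H2COCl, Et3N, THF, rt; then 18, DMAP, toluene, rt
Reagents that add atoms: none
Why: Yamaguchi esterification: DMAP transfers the acyl group of the mixed anhydride to the secondary allylic alcohol with retention at C13 (its C–O bond is not broken).

Step 12
Reactants: 20 the iodoalkenyl ester; 21 (E)-but-2-enal
Product: 22 (2E,5Z,7S)-4-hydroxy-6-methylnona-2,5-dien-7-yl (2R,3R)-3-[(S)-2,2-dimethyl-4-(2-methylprop-2-en-1-yl)-1,3-dioxolan-4-yl]-2-methyl-3-[(triethylsilyl)oxy]propanoate (both epimers at the new carbinol, C10)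
Conditions: 21 (4 equiv), CrCl2 (6 equiv), NiCl2 (2 mol %), DMSO, rt
Reagents that add atoms: none
Why: Nozaki–Hiyama–Kishi reaction: the nickel-catalysed formation of the alkenylchromium species keeps the Z geometry and its 1,2-addition to the enal tolerates the ester, the silyl ether and the acetonide; the new carbinol centre is removed in the next step.

Step 13
Reactants: 22 the bis-allylic alcohol
Product: 23 (2E,5Z,7S)-6-methyl-4-oxonona-2,5-dien-7-yl (2R,3R)-3-[(S)-2,2-dimethyl-4-(2-methylprop-2-en-1-yl)-1,3-dioxolan-4-yl]-2-methyl-3-[(triethylsilyl)oxy]propanoate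
Conditions: DMP, pyridine, CH2Cl2, 0 °C
Reagents that add atoms: none
Why: Dess–Martin oxidation of the bis-allylic alcohol gives the cross-conjugated dienone; because O13 is already acylated, the Z γ-oxy enone cannot close to a lactol or furan.

Step 14
Reactants: 23 the silyloxy dienone
Product: 24 (2E,5Z,7S)-6-methyl-4-oxonona-2,5-dien-7-yl (2R,3R)-3-[(S)-2,2-dimethyl-4-(2-methylprop-2-en-1-yl)-1,3-dioxolan-4-yl]-3-hydroxy-2-methylpropanoate
Conditions: HF·pyridine, pyridine, THF, 0 °C → rt
Reagents that add atoms: none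
Why: buffered fluoride cleaves the triethylsilyl ether (strong Si–F bond) while the acetonide, the ester and the dienone should survive; C3–OH becomes the anchor for boron.

Step 15
Reactants: 24 the C3 alcohol; 25 dibutyl ethenylboronate
Product: 28 (2E,5Z,7S)-6-methyl-4-oxonona-2,5-dien-7-yl (2R)-2-[(5S,6R)-8-hydroxy-2,2,10-trimethyl-1,3,7-trioxa-8-boraspiro[4.6]undec-9-en-6-yl]propanoate (seven-membered ring O3–B–C7=C6–C5–C4–C3), via mixed vinylboronate 26 (not isolated), via cyclic butyl boronate 27 (not isolated)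
Conditions: 25 (1.2 equiv), 4 Å MS, toluene, 40 °C, reduced pressure (BuOH and excess 25 stripped); then second-generation Grubbs catalyst RuCl2(=CHPh)(H2IMes)(PCy3) (10 mol %), toluene (5 mM), 60 °C, Ar sparge; then THF/H2O, rt
Reagents that add atoms: water, O
Why: boron-tethered ring-closing metathesis: after boronate transesterification at C3–OH the ruthenium alkylidene formed on the vinylboron closes onto the 1,1-disubstituted C6 alkene with loss of ethene, and the seven-membered ring can hold the new trisubstituted C6=C7 bond only as the Z isomer (B cis to C5), the two electron-poor enone alkenes being much slower partners than the tethered pair.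

Step 16
Reactants: 28 the cyclic boronic acid hemiester
Product: 29 macrocyclic hydroxy ketone: 14-membered lactone with 2R-methyl, 3R-hydroxy, C4 (S) spiro-joined to the 2,2-dimethyl-1,3-dioxolane (C4–O and C4–CH2O), 6Z C6(CH3)=C7, 8S-methyl, C10=O, 11Z C11=C12(CH3), 13S-ethyl
Conditions: [Rh(OH)((R)-BINAP)]2 (5 mol % Rh), 1,4-dioxane/H2O (10:1), 40 °C, syringe-pump addition of 28 over 12 h (final 2 mM)
Reagents that add atoms: none
Why: Proposed new method: the hydroxorhodium–(R)-BINAP complex (monovalent rhodium) takes the C7 alkenyl group from the boronic hemiester by B-to-Rh transmetalation through a Rh–O–B bridge with retention of the ring-enforced Z geometry, the alkenylrhodium inserts the C8=C9 bond of the crotonyl arm to give an oxa-π-allylrhodium (C9–C10–O), and water protonates it at C9, regenerating Rh–OH and releasing boric acid. The closest known reaction type is the rhodium/BINAP-catalysed asymmetric 1,4-addition of alkenylboronic acids to acyclic (E)-enones (Hayashi–Miyaura reaction), known intermolecularly and for five- and six-membered ring closures but not as a macrocyclisation nor with a tethered boronic hemiester as donor. One ring is closed, the 14-membered lactone ring, by a 14-endo-trig attack of C7 on C8 (C8 and C9 both end up in the ring), while the seven-membered oxaborepine ring is opened in the same turnover and C3–OH is set free. The new stereocentre C8 is set by the ligand: by analogy with the sense known for acyclic (E)-β-alkyl enones, (R)-BINAP should present the Si face of C8 (C9 > CH3 > H), which gives 8S, the existing centres at C13 and C2–C4 being remote from the reacting carbons. The step needs site selectivity (C8 over C12, secured because C12 is β,β-disubstituted and would require a ten-membered ring with a quaternary carbon), 1,4- over 1,2-addition (inherent to alkenylrhodium species with enones) and ring closure over oligomerisation (slow addition at high dilution). Protodemetalation, the main expected leak, only returns 24, which can be resubmitted to step 15.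

Step 17
Reactants: 29 the macrocyclic hydroxy ketone
Product: 30 macrocyclic hydroxy diene: as 29 with C10=CH2 in place of C10=O (2R, 3R, 4S, 6Z, 8S, 11Z, 13S)
Conditions: Zn, CH2Br2, TiCl4 (reagent pre-formed in THF, 0 °C), CH2Cl2, 0 °C → rt
Reagents that add atoms: dibromomethane, BrCBr
Why: Lombardo methylenation: the non-basic zinc/titanium gem-dimetallic methylene reagent should convert the C10 ketone into the exocyclic alkene of the 1,3-diene without enolisation, retro-aldol cleavage of the β-hydroxy lactone or attack on the lactone carbonyl; no stereocentre is affected.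

Step 18
Reactants: 30 the macrocyclic hydroxy diene
Product: 31 macrocyclic β-keto lactone acetonide: as 30 with C3=O in place of C3–OH (2R, 4S, 6Z, 8S, 11Z, 13S)
Conditions: DMP, pyridine, CH2Cl2, 0 °C → rt
Reagents that add atoms: none
Why: Dess–Martin oxidation of the C3 carbinol under buffered, base-free conditions should give the β-keto lactone without enolising C2 (2R kept), the C4 oxygen functions still being masked so that only C3 can be oxidised.

Step 19
Reactants: 31 the β-keto lactone acetonide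
Product: 32 (3R,5S,7Z,9S,12Z,14S)-14-ethyl-5-hydroxy-5-(hydroxymethyl)-3,7,9,13-tetramethyl-11-methylidene-1-oxacyclotetradeca-7,12-diene-2,4-dione (the target)
Conditions: AcOH/THF/H2O (3:1:1), 35 °C
Reagents that add atoms: none
Why: mild acid-catalysed hydrolysis of the terminal acetonide (acetone lost) frees the tertiary C4–OH and the CH2OH without breaking any bond to a stereocentre, the weak acid being chosen to spare the allylic C13–O bond and the β-keto lactone.

Compound list
1 | prop-2-yn-1-ol | C#CCO | starting material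
2 | (2-methylprop-2-en-1-yl)magnesium chloride | C=C(C)C[Mg]Cl | starting material
3 | chloromagnesium (Z)-3-(chloromagnesio)-2-(2-methylprop-2-en-1-yl)prop-2-en-1-olate | C=C(C)C/C(CO[Mg]Cl)=C/[Mg]Cl | intermediate (not isolated)
4 | 4-methyl-2-methylidenepent-4-en-1-ol | C=C(C)CC(=C)CO | intermediate
5 | (S)-[2-(2-methylprop-2-en-1-yl)oxiran-2-yl]methanol | OC[C@@]1(CC(C)=C)CO1 | intermediate
6 | (S)-2-{[(4-methoxybenzyl)oxy]methyl}-4-methylpent-4-ene-1,2-diol | COc1ccc(COC[C@@](O)(CO)CC(C)=C)cc1 | intermediate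
7 | (R)-4-{[(4-methoxybenzyl)oxy]methyl}-2,2-dimethyl-4-(2-methylprop-2-en-1-yl)-1,3-dioxolane | COc1ccc(COC[C@@](O2)(COC2(C)C)CC(C)=C)cc1 | intermediate
8 | (R)-[2,2-dimethyl-4-(2-methylprop-2-en-1-yl)-1,3-dioxolan-4-yl]methanol | OC[C@@](O1)(COC1(C)C)CC(C)=C | intermediate
9 | (S)-2,2-dimethyl-4-(2-methylprop-2-en-1-yl)-1,3-dioxolane-4-carbaldehyde | O=C[C@@](O1)(COC1(C)C)CC(C)=C | intermediate
10 | (R)-4-benzyl-3-propanoyl-1,3-oxazolidin-2-one | CCC(=O)N1[C@H](Cc2ccccc2)COC1=O | starting material
11 | (R)-4-benzyl-3-{(Z)-1-[(dibutylboranyl)oxy]prop-1-en-1-yl}-1,3-oxazolidin-2-one | C/C=C(\OB(CCCC)CCCC)N1[C@H](Cc2ccccc2)COC1=O | intermediate (not isolated)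
12 | (R)-4-benzyl-3-{(2R,3R)-3-[(S)-2,2-dimethyl-4-(2-methylprop-2-en-1-yl)-1,3-dioxolan-4-yl]-3-hydroxy-2-methylpropanoyl}-1,3-oxazolidin-2-one | O=C1OC[C@@H](Cc2ccccc2)N1C(=O)[C@H](C)[C@@H](O)[C@@](O3)(COC3(C)C)CC(C)=C | intermediate
13 | (R)-4-benzyl-3-{(2R,3R)-3-[(S)-2,2-dimethyl-4-(2-methylprop-2-en-1-yl)-1,3-dioxolan-4-yl]-2-methyl-3-[(triethylsilyl)oxy]propanoyl}-1,3-oxazolidin-2-one | O=C1OC[C@@H](Cc2ccccc2)N1C(=O)[C@H](C)[C@@H](O[Si](CC)(CC)CC)[C@@](O3)(COC3(C)C)CC(C)=C | intermediate
14 | (2R,3R)-3-[(S)-2,2-dimethyl-4-(2-methylprop-2-en-1-yl)-1,3-dioxolan-4-yl]-2-methyl-3-[(triethylsilyl)oxy]propaneperoxoic acid | OOC(=O)[C@H](C)[C@@H](O[Si](CC)(CC)CC)[C@@](O1)(COC1(C)C)CC(C)=C | intermediate (not isolated)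
15 | (2R,3R)-3-[(S)-2,2-dimethyl-4-(2-methylprop-2-en-1-yl)-1,3-dioxolan-4-yl]-2-methyl-3-[(triethylsilyl)oxy]propanoic acid | OC(=O)[C@H](C)[C@@H](O[Si](CC)(CC)CC)[C@@](O1)(COC1(C)C)CC(C)=C | intermediate
16 | (S)-pent-1-yn-3-ol | C#C[C@H](CC)O | starting material
17 | bromomagnesium (S,Z)-1-(bromomagnesio)-2-methylpent-1-en-3-olate | Br[Mg]/C=C(/C)[C@H](CC)O[Mg]Br | intermediate (not isolated)
18 | (S,Z)-1-iodo-2-methylpent-1-en-3-ol | I/C=C(/C)[C@H](CC)O | intermediate
19 | mixed anhydride of acid 15 with 2,4,6-trichlorobenzoic acid | Clc1cc(Cl)c(C(=O)OC(=O)[C@H](C)[C@@H](O[Si](CC)(CC)CC)[C@@](O2)(COC2(C)C)CC(C)=C)c(Cl)c1 | intermediate (not isolated)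
20 | (S,Z)-1-iodo-2-methylpent-1-en-3-yl (2R,3R)-3-[(S)-2,2-dimethyl-4-(2-methylprop-2-en-1-yl)-1,3-dioxolan-4-yl]-2-methyl-3-[(triethylsilyl)oxy]propanoate | I/C=C(/C)[C@H](CC)OC(=O)[C@H](C)[C@@H](O[Si](CC)(CC)CC)[C@@](O1)(COC1(C)C)CC(C)=C | intermediate
21 | (E)-but-2-enal | C/C=C/C=O | starting material
22 | (2E,5Z,7S)-4-hydroxy-6-methylnona-2,5-dien-7-yl (2R,3R)-3-[(S)-2,2-dimethyl-4-(2-methylprop-2-en-1-yl)-1,3-dioxolan-4-yl]-2-methyl-3-[(triethylsilyl)oxy]propanoate (carbinol epimers) | C/C=C/C(O)/C=C(/C)[C@H](CC)OC(=O)[C@H](C)[C@@H](O[Si](CC)(CC)CC)[C@@](O1)(COC1(C)C)CC(C)=C | intermediate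
23 | (2E,5Z,7S)-6-methyl-4-oxonona-2,5-dien-7-yl (2R,3R)-3-[(S)-2,2-dimethyl-4-(2-methylprop-2-en-1-yl)-1,3-dioxolan-4-yl]-2-methyl-3-[(triethylsilyl)oxy]propanoate | C/C=C/C(=O)/C=C(/C)[C@H](CC)OC(=O)[C@H](C)[C@@H](O[Si](CC)(CC)CC)[C@@](O1)(COC1(C)C)CC(C)=C | intermediate
24 | (2E,5Z,7S)-6-methyl-4-oxonona-2,5-dien-7-yl (2R,3R)-3-[(S)-2,2-dimethyl-4-(2-methylprop-2-en-1-yl)-1,3-dioxolan-4-yl]-3-hydroxy-2-methylpropanoate | C/C=C/C(=O)/C=C(/C)[C@H](CC)OC(=O)[C@H](C)[C@@H](O)[C@@](O1)(COC1(C)C)CC(C)=C | intermediate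
25 | dibutyl ethenylboronate | C=CB(OCCCC)OCCCC | starting material
26 | (2E,5Z,7S)-6-methyl-4-oxonona-2,5-dien-7-yl (2R,3R)-3-{[butoxy(ethenyl)boranyl]oxy}-3-[(S)-2,2-dimethyl-4-(2-methylprop-2-en-1-yl)-1,3-dioxolan-4-yl]-2-methylpropanoate | C/C=C/C(=O)/C=C(/C)[C@H](CC)OC(=O)[C@H](C)[C@@H](OB(C=C)OCCCC)[C@@](O1)(COC1(C)C)CC(C)=C | intermediate (not isolated)
27 | (2E,5Z,7S)-6-methyl-4-oxonona-2,5-dien-7-yl (2R)-2-[(5S,6R)-8-butoxy-2,2,10-trimethyl-1,3,7-trioxa-8-boraspiro[4.6]undec-9-en-6-yl]propanoate | C/C=C/C(=O)/C=C(/C)[C@H](CC)OC(=O)[C@H](C)[C@H]1OB(OCCCC)/C=C(/C)C[C@@]12OC(C)(C)OC2 | intermediate (not isolated)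
28 | (2E,5Z,7S)-6-methyl-4-oxonona-2,5-dien-7-yl (2R)-2-[(5S,6R)-8-hydroxy-2,2,10-trimethyl-1,3,7-trioxa-8-boraspiro[4.6]undec-9-en-6-yl]propanoate | C/C=C/C(=O)/C=C(/C)[C@H](CC)OC(=O)[C@H](C)[C@H]1OB(O)/C=C(/C)C[C@@]12OC(C)(C)OC2 | intermediate
29 | macrocyclic hydroxy ketone (14-membered lactone; 2R-Me, 3R-OH, 4S spiro-acetonide on C4–O/C4–CH2O, 6Z, 8S-Me, C10=O, 11Z, 13S-Et) | O=C1/C=C(/C)[C@H](CC)OC(=O)[C@H](C)[C@@H](O)[C@@](O2)(COC2(C)C)C/C(C)=C\[C@@H](C)C1 | intermediate
30 | macrocyclic hydroxy diene (as 29, C10=CH2) | C=C1/C=C(/C)[C@H](CC)OC(=O)[C@H](C)[C@@H](O)[C@@](O2)(COC2(C)C)C/C(C)=C\[C@@H](C)C1 | intermediate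
31 | macrocyclic β-keto lactone acetonide (as 30, C3=O) | C=C1/C=C(/C)[C@H](CC)OC(=O)[C@H](C)C(=O)[C@@](O2)(COC2(C)C)C/C(C)=C\[C@@H](C)C1 | intermediate
32 | (3R,5S,7Z,9S,12Z,14S)-14-ethyl-5-hydroxy-5-(hydroxymethyl)-3,7,9,13-tetramethyl-11-methylidene-1-oxacyclotetradeca-7,12-diene-2,4-dione | C=C1/C=C(/C)[C@H](CC)OC(=O)[C@H](C)C(=O)[C@@](O)(CO)C/C(C)=C\[C@@H](C)C1 | target

Total step count: 19. Longest linear sequence: 18 steps (steps 1–9 and 11–19; step 10 is the one-step side branch).

Steps most likely to fail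

Step 16 (Proposed new method). The insertion of the tethered enone into the alkenyl–rhodium bond across a 14-membered ring may be slower than protodemetalation by water or intermolecular addition, and the conformational bias of the forming ring may oppose the ligand at the C8 face. The fallback uses known reactions only: the C7–C8 bond is made intermolecularly and the ring is closed at C10–C11. It sets out from 20: HF·pyridine gives the C3 alcohol F1. Compound 25 and the second-generation Grubbs catalyst, as in step 15, then lead through the mixed vinylboronate F2 and the cyclic butyl boronate F3, neither isolated, to the iodoalkenyl cyclic boronic acid hemiester F4. A Hayashi–Miyaura 1,4-addition of F4 to (E)-but-2-enal 21 ([RhCl(C2H4)2]2, a chiral 2,5-diphenylbicyclo[2.2.2]octa-2,5-diene ligand of the antipode that attacks the Si face of C8, KOH, dioxane/H2O) should give the 8S aldehyde F5. An intramolecular Nozaki–Hiyama–Kishi reaction (CrCl2, NiCl2, DMSO/THF, high dilution) closes the ring between C11 and C10 to the macrocyclic allylic alcohol F6, and MnO2, which oxidises only the allylic C10–OH, returns the route at 29.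

Step 15. The ruthenium alkylidene may engage the crotonyl C8=C9 bond (loss of propene, cross- or large-ring metathesis) or initiate poorly on the vinylboronate, and boronate exchange at the hindered C3–OH may stay incomplete. The fallback runs the metathesis before any enone exists: from 20 through the C3 alcohol F1 to the iodoalkenyl cyclic boronic acid hemiester F4 as described above. An intermolecular Nozaki–Hiyama–Kishi addition of F4 to 21 then gives the bis-allylic alcohol F7, and MnO2 oxidation of its allylic carbinol returns the route at 28.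

Step 17. Conversion of the hindered, conjugated C10 ketone may stall, and the Lewis-acidic titanium reagent may open the acetonide or isomerise the C11=C12 bond. The fallback is a Peterson olefination: from 29, Me3SiCH2MgCl with CeCl3 (THF, −78 °C) adds to C10 to give the β-hydroxysilane F8 (either C10 epimer), and HF·pyridine effects the elimination, returning the route at 30.

Further compounds
F1 | step 16 | (S,Z)-1-iodo-2-methylpent-1-en-3-yl (2R,3R)-3-[(S)-2,2-dimethyl-4-(2-methylprop-2-en-1-yl)-1,3-dioxolan-4-yl]-3-hydroxy-2-methylpropanoate | I/C=C(/C)[C@H](CC)OC(=O)[C@H](C)[C@@H](O)[C@@](O1)(COC1(C)C)CC(C)=C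
F2 | step 16 | (S,Z)-1-iodo-2-methylpent-1-en-3-yl (2R,3R)-3-{[butoxy(ethenyl)boranyl]oxy}-3-[(S)-2,2-dimethyl-4-(2-methylprop-2-en-1-yl)-1,3-dioxolan-4-yl]-2-methylpropanoate | I/C=C(/C)[C@H](CC)OC(=O)[C@H](C)[C@@H](OB(C=C)OCCCC)[C@@](O1)(COC1(C)C)CC(C)=C
F3 | step 16 | (S,Z)-1-iodo-2-methylpent-1-en-3-yl (2R)-2-[(5S,6R)-8-butoxy-2,2,10-trimethyl-1,3,7-trioxa-8-boraspiro[4.6]undec-9-en-6-yl]propanoate | I/C=C(/C)[C@H](CC)OC(=O)[C@H](C)[C@H]1OB(OCCCC)/C=C(/C)C[C@@]12OC(C)(C)OC2
F4 | step 16 | (S,Z)-1-iodo-2-methylpent-1-en-3-yl (2R)-2-[(5S,6R)-8-hydroxy-2,2,10-trimethyl-1,3,7-trioxa-8-boraspiro[4.6]undec-9-en-6-yl]propanoate | I/C=C(/C)[C@H](CC)OC(=O)[C@H](C)[C@H]1OB(O)/C=C(/C)C[C@@]12OC(C)(C)OC2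
F5 | step 16 | (S,Z)-1-iodo-2-methylpent-1-en-3-yl (2R,3R)-3-{(S)-4-[(2Z,4S)-2,4-dimethyl-6-oxohex-2-en-1-yl]-2,2-dimethyl-1,3-dioxolan-4-yl}-3-hydroxy-2-methylpropanoate | I/C=C(/C)[C@H](CC)OC(=O)[C@H](C)[C@@H](O)[C@@](O1)(COC1(C)C)C/C(C)=C\[C@@H](C)CC=O
F6 | step 16 | macrocyclic diol (as 29 with C10–OH in place of C10=O, both C10 epimers) | OC1/C=C(/C)[C@H](CC)OC(=O)[C@H](C)[C@@H](O)[C@@](O2)(COC2(C)C)C/C(C)=C\[C@@H](C)C1
F7 | step 15 | (2E,5Z,7S)-4-hydroxy-6-methylnona-2,5-dien-7-yl (2R)-2-[(5S,6R)-8-hydroxy-2,2,10-trimethyl-1,3,7-trioxa-8-boraspiro[4.6]undec-9-en-6-yl]propanoate (carbinol epimers) | C/C=C/C(O)/C=C(/C)[C@H](CC)OC(=O)[C@H](C)[C@H]1OB(O)/C=C(/C)C[C@@]12OC(C)(C)OC2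
F8 | step 17 | macrocyclic β-hydroxysilane (as 29 with C10 carrying OH and CH2SiMe3, both C10 epimers) | C[Si](C)(C)CC1(O)/C=C(/C)[C@H](CC)OC(=O)[C@H](C)[C@@H](O)[C@@](O2)(COC2(C)C)C/C(C)=C\[C@@H](C)C1
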